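**Plan**

- Ring numbering: C1 (methoxy-bearing), C2, C3 (C=O), C4 (quaternary epoxide carbon carrying the farnesyl chain), C5 (epoxide CH), C6 (CHOH). The C3 ketone beside the oxygenated quaternary C4 of the one carbocycle is a latent α-ketol, and this is what allows an aldehyde–ketone benzoin union across C3–C4.
- Retrosynthetic cuts: epoxide C5–O (back to C4-OH/C5-OMs), the C1=C2 enol ether (back to a C1 dimethyl ketal), C3–C4 (benzoin), C4–farnesyl (allylbarium addition), C1–C2 (Claisen condensation).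
- Forward order: diethyl D-tartrate supplies C1, C6, C5 and C4; C2–C3 are added at C1, the farnesyl chain at C4, the carbocycle then closes at C3–C4, and the oxirane is formed last.
- Stereochemistry: C5 and C6 come from D-tartrate; C4 is set in the benzoin (OH trans to the C5 oxygen); C5 is inverted in the epoxide closure, which leaves the oxirane cis to the C6 hydroxyl as in the target.

Key step: step 10

Assumption: the (5aR,10bS) antipode of the triazolium salt is taken as the one matched to the substrate's chair preference; if the pairing proves mismatched, the mirror-image salt is used and nothing else in the route changes.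

**Route**

Step 1
Reactants: 1 diethyl D-tartrate
Product: 2 diethyl (2S,3S)-2-[(tert-butyldimethylsilyl)oxy]-3-hydroxybutanedioate
Conditions: TBSCl (1.05 equiv), imidazole, DMF, 0 °C
Reagents that add atoms: tert-butyldimethylsilyl chloride, CC(C)(C)[Si](C)(C)Cl
Why: Silyl ether formation on a C2-symmetric diol, where either hydroxyl gives the same product and the first bulky silyl group slows a second silylation, so one equivalent should stop at the mono-ether without touching the stereocentres.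

Step 2
Reactants: 2 diethyl (2S,3S)-2-[(tert-butyldimethylsilyl)oxy]-3-hydroxybutanedioate
Product: 3 ethyl (2S,3R)-2-[(tert-butyldimethylsilyl)oxy]-3,4-dihydroxybutanoate
Conditions: BH3·SMe2, NaBH4 (5 mol %), THF, 0 °C to rt; MeOH quench
Reagents that add atoms: none
Why: Hydroxyl-directed borane reduction of an α-hydroxy ester, in which the free hydroxyl forms an alkoxyborane that delivers hydride only to the neighbouring ester, so the ester beside the silyl ether and both stereocentres should remain untouched.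

Step 3
Reactants: 3 ethyl (2S,3R)-2-[(tert-butyldimethylsilyl)oxy]-3,4-dihydroxybutanoate
Product: 4 ethyl (2S,3R)-2-[(tert-butyldimethylsilyl)oxy]-3,4-bis[(triethylsilyl)oxy]butanoate
Conditions: TESCl (2.5 equiv), imidazole, DMF, 0 °C
Reagents that add atoms: chlorotriethylsilane, CC[Si](Cl)(CC)CC
Why: Silyl ether formation that caps both hydroxyls with the more labile triethylsilyl group (later oxidised off at the primary position and removed beside TBS at the future C5), done promptly so that diol 3 cannot lactonise.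

Step 4
Reactants: 4 ethyl (2S,3R)-2-[(tert-butyldimethylsilyl)oxy]-3,4-bis[(triethylsilyl)oxy]butanoate; 5 tert-butyl acetate
Product: 7 tert-butyl (4S,5R)-4-[(tert-butyldimethylsilyl)oxy]-3-oxo-5,6-bis[(triethylsilyl)oxy]hexanoate, via lithium enolate of tert-butyl acetate 6 (not isolated)
Conditions: LiN(iPr)2 (3.3 equiv), 5 (3.3 equiv), THF, −78 °C; then 4, −78 to −30 °C; aq NH4Cl
Reagents that add atoms: none
Why: Crossed Claisen condensation in which the excess ester enolate acylates on the ethyl ester and the product is held as its doubly stabilised enolate, which should prevent over-addition and shield the adjacent α-silyloxy stereocentre from epimerisation while adding C2 and C3.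

Step 5
Reactants: 7 tert-butyl (4S,5R)-4-[(tert-butyldimethylsilyl)oxy]-3-oxo-5,6-bis[(triethylsilyl)oxy]hexanoate
Product: 8 tert-butyl (4S,5R)-4-[(tert-butyldimethylsilyl)oxy]-3,3-dimethoxy-5,6-bis[(triethylsilyl)oxy]hexanoate
Conditions: MeOSiMe3 (4 equiv), TMSOTf (10 mol %), CH2Cl2, −78 to −40 °C; pyridine quench
Reagents that add atoms: methoxytrimethylsilane, CO[Si](C)(C)C
Why: Silyl-transfer acetalisation of a ketone, driven by formation of the Si–O–Si bond under aprotic conditions at low temperature, where the silyl ethers and tert-butyl ester should survive and the β,β-dimethoxy ester should not lose methanol.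

Step 6
Reactants: 8 tert-butyl (4S,5R)-4-[(tert-butyldimethylsilyl)oxy]-3,3-dimethoxy-5,6-bis[(triethylsilyl)oxy]hexanoate
Product: 9 tert-butyl (4S,5S)-4-[(tert-butyldimethylsilyl)oxy]-3,3-dimethoxy-6-oxo-5-[(triethylsilyl)oxy]hexanoate
Conditions: (COCl)2, DMSO, CH2Cl2, −78 to −35 °C; Et3N, −78 to 0 °C
Reagents that add atoms: none
Why: Swern oxidation applied directly to a primary triethylsilyl ether, whose unhindered oxygen is attacked by the chlorosulfonium salt with loss of the silyl chloride before base collapses the alkoxysulfonium ion to the aldehyde, leaving the secondary TES and TBS ethers, the ketal and the α-silyloxy stereocentre intact at low temperature.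

Step 7
Reactants: 9 tert-butyl (4S,5S)-4-[(tert-butyldimethylsilyl)oxy]-3,3-dimethoxy-6-oxo-5-[(triethylsilyl)oxy]hexanoate; 10 (2E,6E)-farnesyl chloride
Product: 12 tert-butyl (4S,5R,8E,12E)-4-[(tert-butyldimethylsilyl)oxy]-6-hydroxy-3,3-dimethoxy-9,13,17-trimethyl-5-[(triethylsilyl)oxy]octadeca-8,12,16-trienoate (mixture of C6 epimers), via (2E,6E)-farnesylbarium chloride 11 (not isolated)
Conditions: BaI2, Li, biphenyl, THF, rt (active Ba); 10, −78 °C; then 9, −78 °C; aq NH4Cl at −78 °C
Reagents that add atoms: none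
Why: Grignard-type carbonyl allylation with an allylbarium reagent, which at −78 °C reacts at its unsubstituted α-carbon with retention of the E geometry, so the linear farnesyl carbinol should form instead of the branched γ-adduct while the tert-butyl ester stays inert; the new carbinol centre arises as a mixture that is erased by oxidation in step 9.

Step 8
Reactants: 12 tert-butyl (4S,5R,8E,12E)-4-[(tert-butyldimethylsilyl)oxy]-6-hydroxy-3,3-dimethoxy-9,13,17-trimethyl-5-[(triethylsilyl)oxy]octadeca-8,12,16-trienoate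
Product: 13 (4S,5R,8E,12E)-4-[(tert-butyldimethylsilyl)oxy]-3,3-dimethoxy-9,13,17-trimethyl-5-[(triethylsilyl)oxy]octadeca-8,12,16-triene-1,6-diol (mixture of C6 epimers)
Conditions: LiAlH4, Et2O, 0 °C; H2O/NaOH work-up
Reagents that add atoms: none
Why: Hydride reduction of an ester to the primary alcohol, which at 0 °C should leave the silyl ethers, the ketal and the isolated trisubstituted alkenes alone.

Step 9
Reactants: 13 (4S,5R,8E,12E)-4-[(tert-butyldimethylsilyl)oxy]-3,3-dimethoxy-9,13,17-trimethyl-5-[(triethylsilyl)oxy]octadeca-8,12,16-triene-1,6-diol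
Product: 14 (4S,5S,8E,12E)-4-[(tert-butyldimethylsilyl)oxy]-3,3-dimethoxy-9,13,17-trimethyl-6-oxo-5-[(triethylsilyl)oxy]octadeca-8,12,16-trienal
Conditions: Dess–Martin periodinane (3 equiv), NaHCO3, CH2Cl2, 0 °C to rt; used at once
Reagents that add atoms: none
Why: Dess–Martin oxidation of both alcohols in one operation under buffered, non-basic conditions, the usual way to reach a β,γ-unsaturated ketone without conjugation and an α-silyloxy ketone without epimerisation.

Step 10
Reactants: 14 (4S,5S,8E,12E)-4-[(tert-butyldimethylsilyl)oxy]-3,3-dimethoxy-9,13,17-trimethyl-6-oxo-5-[(triethylsilyl)oxy]octadeca-8,12,16-trienal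
Product: 15 (2R,3S,4S)-4-[(tert-butyldimethylsilyl)oxy]-2-hydroxy-5,5-dimethoxy-3-[(triethylsilyl)oxy]-2-[(2E,6E)-3,7,11-trimethyldodeca-2,6,10-trien-1-yl]cyclohexan-1-one
Conditions: (5aR,10bS)-2-(pentafluorophenyl)-5a,10b-dihydro-4H,6H-indeno[2,1-b][1,2,4]triazolo[4,3-d][1,4]oxazin-2-ium tetrafluoroborate (20 mol %), Et3N (20 mol %), toluene (0.02 M), rt
Reagents that add atoms: none
Why: The triazolylidene freed by Et3N adds to the unhindered C3 aldehyde and proton transfer gives the hydroxy-enamine (acyl anion equivalent), whose nucleophilic carbon attacks the C4 ketone before the catalyst is expelled from the resulting alkoxide; this is the carbene-catalysed intramolecular crossed aldehyde–ketone benzoin reaction, established for five- and six-membered α-ketols. The carbocycle closes in a 6-exo-trig mode by forming C3–C4. The new C4 stereocentre is controlled by a chair transition state in which the trans C5 and C6 silyloxy groups are equatorial and the ketone oxygen, hydrogen-bonded to the enol OH, is equatorial as well, so the C4 hydroxyl should end up trans to the C5 oxygen with the farnesyl arm axial, and the aminoindanol backbone of the matched catalyst antipode blocks the other ketone face. Chemoselectivity is inherent, because only the aldehyde can become the acyl anion equivalent and the ketone is the only electrophile within reach of a six-membered ring. The step needs the β,γ-double bond to stay out of conjugation, C5 to stay unepimerised and the β-ketal aldehyde to keep its methanol, and the acidic N-C6F5 triazolium salt secures this by allowing a weak amine base in a non-polar solvent at room temperature.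

Step 11
Reactants: 15 (2R,3S,4S)-4-[(tert-butyldimethylsilyl)oxy]-2-hydroxy-5,5-dimethoxy-3-[(triethylsilyl)oxy]-2-[(2E,6E)-3,7,11-trimethyldodeca-2,6,10-trien-1-yl]cyclohexan-1-one
Product: 16 (4S,5S,6R)-4-[(tert-butyldimethylsilyl)oxy]-5,6-dihydroxy-3-methoxy-6-[(2E,6E)-3,7,11-trimethyldodeca-2,6,10-trien-1-yl]cyclohex-2-en-1-one
Conditions: CSA (0.2 equiv), MeOH/CH2Cl2 (1:5), 0 °C to rt
Reagents that add atoms: none
Why: Acid-catalysed methanolysis of the triethylsilyl ether together with β-elimination of methanol from the β-keto ketal (oxocarbenium ion, loss of a C2 proton), which should give the conjugated vinylogous ester as the thermodynamic product with the methoxy group necessarily on C1 while the sturdier TBS ether at C6 survives.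

Step 12
Reactants: 16 (4S,5S,6R)-4-[(tert-butyldimethylsilyl)oxy]-5,6-dihydroxy-3-methoxy-6-[(2E,6E)-3,7,11-trimethyldodeca-2,6,10-trien-1-yl]cyclohex-2-en-1-one
Product: 17 (1S,2R,6S)-6-[(tert-butyldimethylsilyl)oxy]-2-hydroxy-5-methoxy-3-oxo-2-[(2E,6E)-3,7,11-trimethyldodeca-2,6,10-trien-1-yl]cyclohex-4-en-1-yl methanesulfonate
Conditions: MsCl (1.2 equiv), Et3N, CH2Cl2, −20 °C
Reagents that add atoms: methanesulfonyl chloride, CS(=O)(=O)Cl
Why: Sulfonylation by the sulfene pathway, which should esterify the secondary C5 hydroxyl while the tertiary C4 hydroxyl is too hindered to react.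

Step 13
Reactants: 17 (1S,2R,6S)-6-[(tert-butyldimethylsilyl)oxy]-2-hydroxy-5-methoxy-3-oxo-2-[(2E,6E)-3,7,11-trimethyldodeca-2,6,10-trien-1-yl]cyclohex-4-en-1-yl methanesulfonate
Product: 18 (1R,5S,6R)-5-[(tert-butyldimethylsilyl)oxy]-4-methoxy-1-[(2E,6E)-3,7,11-trimethyldodeca-2,6,10-trien-1-yl]-7-oxabicyclo[4.1.0]hept-3-en-2-one
Conditions: K2CO3 (2 equiv), MeOH, 0 °C to rt
Reagents that add atoms: none
Why: Intramolecular Williamson etherification (3-exo-tet), in which the C4 alkoxide, trans to the C5 mesylate, displaces it with inversion at C5 and so places the oxirane on the face of the C6 silyloxy group; C6 stays silylated so that it cannot compete as a second trans alkoxide.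

Step 14
Reactants: 18 (1R,5S,6R)-5-[(tert-butyldimethylsilyl)oxy]-4-methoxy-1-[(2E,6E)-3,7,11-trimethyldodeca-2,6,10-trien-1-yl]-7-oxabicyclo[4.1.0]hept-3-en-2-one
Product: 19 yanuthone X2, (1R,5S,6R)-5-hydroxy-4-methoxy-1-[(2E,6E)-3,7,11-trimethyldodeca-2,6,10-trien-1-yl]-7-oxabicyclo[4.1.0]hept-3-en-2-one
Conditions: Bu4NF, AcOH (1:1), THF, 0 °C to rt
Reagents that add atoms: none
Why: Fluoride-mediated desilylation under acetic acid buffering, which should cleave the Si–O bond without opening the epoxide or attacking the vinylogous ester, and the freed C6 hydroxyl is cis to the oxirane so no Payne-type migration can follow.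

**Compound list**

1 | diethyl D-tartrate, diethyl (2S,3S)-2,3-dihydroxybutanedioate | CCOC(=O)[C@@H](O)[C@H](O)C(=O)OCC | starting material
2 | diethyl (2S,3S)-2-[(tert-butyldimethylsilyl)oxy]-3-hydroxybutanedioate | CCOC(=O)[C@@H](O[Si](C)(C)C(C)(C)C)[C@H](O)C(=O)OCC | intermediate
3 | ethyl (2S,3R)-2-[(tert-butyldimethylsilyl)oxy]-3,4-dihydroxybutanoate | CCOC(=O)[C@@H](O[Si](C)(C)C(C)(C)C)[C@H](O)CO | intermediate
4 | ethyl (2S,3R)-2-[(tert-butyldimethylsilyl)oxy]-3,4-bis[(triethylsilyl)oxy]butanoate | CCOC(=O)[C@@H](O[Si](C)(C)C(C)(C)C)[C@H](O[Si](CC)(CC)CC)CO[Si](CC)(CC)CC | intermediate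
5 | tert-butyl acetate | CC(=O)OC(C)(C)C | starting material
6 | lithium enolate of tert-butyl acetate (not isolated) | [Li]OC(=C)OC(C)(C)C | intermediate
7 | tert-butyl (4S,5R)-4-[(tert-butyldimethylsilyl)oxy]-3-oxo-5,6-bis[(triethylsilyl)oxy]hexanoate | CC(C)(C)OC(=O)CC(=O)[C@@H](O[Si](C)(C)C(C)(C)C)[C@H](O[Si](CC)(CC)CC)CO[Si](CC)(CC)CC | intermediate
8 | tert-butyl (4S,5R)-4-[(tert-butyldimethylsilyl)oxy]-3,3-dimethoxy-5,6-bis[(triethylsilyl)oxy]hexanoate | CC(C)(C)OC(=O)CC(OC)(OC)[C@@H](O[Si](C)(C)C(C)(C)C)[C@H](O[Si](CC)(CC)CC)CO[Si](CC)(CC)CC | intermediate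
9 | tert-butyl (4S,5S)-4-[(tert-butyldimethylsilyl)oxy]-3,3-dimethoxy-6-oxo-5-[(triethylsilyl)oxy]hexanoate | CC(C)(C)OC(=O)CC(OC)(OC)[C@@H](O[Si](C)(C)C(C)(C)C)[C@H](O[Si](CC)(CC)CC)C=O | intermediate
10 | (2E,6E)-farnesyl chloride, (2E,6E)-1-chloro-3,7,11-trimethyldodeca-2,6,10-triene | ClC/C=C(\C)CC/C=C(\C)CCC=C(C)C | starting material
11 | (2E,6E)-farnesylbarium chloride (not isolated) | Cl[Ba]C/C=C(\C)CC/C=C(\C)CCC=C(C)C | intermediate
12 | tert-butyl (4S,5R,8E,12E)-4-[(tert-butyldimethylsilyl)oxy]-6-hydroxy-3,3-dimethoxy-9,13,17-trimethyl-5-[(triethylsilyl)oxy]octadeca-8,12,16-trienoate (C6 epimers) | CC(C)(C)OC(=O)CC(OC)(OC)[C@@H](O[Si](C)(C)C(C)(C)C)[C@H](O[Si](CC)(CC)CC)C(O)C/C=C(\C)CC/C=C(\C)CCC=C(C)C | intermediate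
13 | (4S,5R,8E,12E)-4-[(tert-butyldimethylsilyl)oxy]-3,3-dimethoxy-9,13,17-trimethyl-5-[(triethylsilyl)oxy]octadeca-8,12,16-triene-1,6-diol (C6 epimers) | OCCC(OC)(OC)[C@@H](O[Si](C)(C)C(C)(C)C)[C@H](O[Si](CC)(CC)CC)C(O)C/C=C(\C)CC/C=C(\C)CCC=C(C)C | intermediate
14 | (4S,5S,8E,12E)-4-[(tert-butyldimethylsilyl)oxy]-3,3-dimethoxy-9,13,17-trimethyl-6-oxo-5-[(triethylsilyl)oxy]octadeca-8,12,16-trienal | O=CCC(OC)(OC)[C@@H](O[Si](C)(C)C(C)(C)C)[C@H](O[Si](CC)(CC)CC)C(=O)C/C=C(\C)CC/C=C(\C)CCC=C(C)C | intermediate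
15 | (2R,3S,4S)-4-[(tert-butyldimethylsilyl)oxy]-2-hydroxy-5,5-dimethoxy-3-[(triethylsilyl)oxy]-2-[(2E,6E)-3,7,11-trimethyldodeca-2,6,10-trien-1-yl]cyclohexan-1-one | O=C1CC(OC)(OC)[C@@H](O[Si](C)(C)C(C)(C)C)[C@H](O[Si](CC)(CC)CC)[C@]1(O)C/C=C(\C)CC/C=C(\C)CCC=C(C)C | intermediate
16 | (4S,5S,6R)-4-[(tert-butyldimethylsilyl)oxy]-5,6-dihydroxy-3-methoxy-6-[(2E,6E)-3,7,11-trimethyldodeca-2,6,10-trien-1-yl]cyclohex-2-en-1-one | COC1=CC(=O)[C@@](O)(C/C=C(\C)CC/C=C(\C)CCC=C(C)C)[C@@H](O)[C@@H]1O[Si](C)(C)C(C)(C)C | intermediate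
17 | (1S,2R,6S)-6-[(tert-butyldimethylsilyl)oxy]-2-hydroxy-5-methoxy-3-oxo-2-[(2E,6E)-3,7,11-trimethyldodeca-2,6,10-trien-1-yl]cyclohex-4-en-1-yl methanesulfonate | COC1=CC(=O)[C@@](O)(C/C=C(\C)CC/C=C(\C)CCC=C(C)C)[C@@H](OS(C)(=O)=O)[C@@H]1O[Si](C)(C)C(C)(C)C | intermediate
18 | (1R,5S,6R)-5-[(tert-butyldimethylsilyl)oxy]-4-methoxy-1-[(2E,6E)-3,7,11-trimethyldodeca-2,6,10-trien-1-yl]-7-oxabicyclo[4.1.0]hept-3-en-2-one | COC1=CC(=O)[C@]2(C/C=C(\C)CC/C=C(\C)CCC=C(C)C)O[C@@H]2[C@@H]1O[Si](C)(C)C(C)(C)C | intermediate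
19 | yanuthone X2, (1R,5S,6R)-5-hydroxy-4-methoxy-1-[(2E,6E)-3,7,11-trimethyldodeca-2,6,10-trien-1-yl]-7-oxabicyclo[4.1.0]hept-3-en-2-one | COC1=CC(=O)[C@]2(C/C=C(\C)CC/C=C(\C)CCC=C(C)C)O[C@@H]2[C@@H]1O | target

**Step count and risks**

Total step count: 14. Longest linear sequence: 14 steps (1 to 19); compounds 5 and 10 are purchased.

Steps most likely to fail:

Step 10 (benzoin ring closure). The amine base may move the β,γ-double bond of the ketone into conjugation, epimerise C5, trigger loss of methanol from the β-ketal aldehyde or an aldol closure from C5 onto the aldehyde, and the acyl anion equivalent may attack the wrong ketone face. Fallback: the C3–C4 bond would be formed reductively instead. Starting from keto aldehyde 14, SmI2 (THF, t-BuOH, −78 °C) should bring about a ketyl pinacol cyclisation to the cis-diol (1S,2S,3S,4S)-4-[(tert-butyldimethylsilyl)oxy]-5,5-dimethoxy-3-[(triethylsilyl)oxy]-2-[(2E,6E)-3,7,11-trimethyldodeca-2,6,10-trien-1-yl]cyclohexane-1,2-diol F1, in which the new hydroxyls are expected anti to the C5 silyloxy group. Oxidation of the secondary carbinol beside the tertiary one (Dess–Martin periodinane, NaHCO3) would then come back to the route at α-ketol 15.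

Step 7 (farnesylbarium addition). The reagent may lose its α-regioselectivity or its alkene geometry on warming, enolise the α-silyloxy aldehyde, or provoke silyl migration onto the new alkoxide. Fallback: the chain would be brought in as a sulfone-stabilised carbanion, which can react only at C1 of the farnesyl unit. Chloride 10 and PhSO2Na (DMF) should give (2E,6E)-farnesyl phenyl sulfone F2. Its lithio derivative (n-BuLi, THF, −78 °C) would add to aldehyde 9 to give tert-butyl (4S,5R,8E,12E)-4-[(tert-butyldimethylsilyl)oxy]-6-hydroxy-3,3-dimethoxy-9,13,17-trimethyl-7-(phenylsulfonyl)-5-[(triethylsilyl)oxy]octadeca-8,12,16-trienoate F3 as a diastereomer mixture. Dess–Martin oxidation would give tert-butyl (4S,5S,8E,12E)-4-[(tert-butyldimethylsilyl)oxy]-3,3-dimethoxy-9,13,17-trimethyl-6-oxo-7-(phenylsulfonyl)-5-[(triethylsilyl)oxy]octadeca-8,12,16-trienoate F4. SmI2 (THF/MeOH, −78 °C) would remove the sulfonyl group with kinetic α-protonation of the dienolate to give tert-butyl (4S,5S,8E,12E)-4-[(tert-butyldimethylsilyl)oxy]-3,3-dimethoxy-9,13,17-trimethyl-6-oxo-5-[(triethylsilyl)oxy]octadeca-8,12,16-trienoate F5. LiAlH4 then reduces ketone and ester together and rejoins the route at diol 13.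

Step 5 (ketalisation of the β-keto ester). The oxocarbenium ion may drain into the conjugated β-methoxy enoate by loss of methanol, the hindered ketone may react incompletely, or the Lewis acid may strip the tert-butyl ester or a triethylsilyl ether. Fallback: the ketal would be built on a ketone that is not part of a β-dicarbonyl, and the ester revealed afterwards under basic conditions.
- Ester 4 with MeNH(OMe)·HCl and iPrMgCl (THF, −20 °C) should give (2S,3R)-2-[(tert-butyldimethylsilyl)oxy]-N-methoxy-N-methyl-3,4-bis[(triethylsilyl)oxy]butanamide F6.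
- AllylMgBr (THF, −78 °C) would give (5S,6R)-5-[(tert-butyldimethylsilyl)oxy]-6,7-bis[(triethylsilyl)oxy]hept-1-en-4-one F7.
- Silyl-transfer acetalisation as in step 5 would give (5S,6R)-5-[(tert-butyldimethylsilyl)oxy]-4,4-dimethoxy-6,7-bis[(triethylsilyl)oxy]hept-1-ene F8.
- Ozonolysis in CH2Cl2/methanolic NaOH at −78 °C would convert the vinyl group directly into the ester, methyl (4S,5R)-4-[(tert-butyldimethylsilyl)oxy]-3,3-dimethoxy-5,6-bis[(triethylsilyl)oxy]hexanoate F9.
- F9 would then pass through the chemistry of steps 6 and 7 via methyl (4S,5S)-4-[(tert-butyldimethylsilyl)oxy]-3,3-dimethoxy-6-oxo-5-[(triethylsilyl)oxy]hexanoate F10 and methyl (4S,5R,8E,12E)-4-[(tert-butyldimethylsilyl)oxy]-6-hydroxy-3,3-dimethoxy-9,13,17-trimethyl-5-[(triethylsilyl)oxy]octadeca-8,12,16-trienoate F11.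
- LiAlH4 reduction of F11 returns to the route at diol 13.

**Further compounds**

F1 | step 10 | (1S,2S,3S,4S)-4-[(tert-butyldimethylsilyl)oxy]-5,5-dimethoxy-3-[(triethylsilyl)oxy]-2-[(2E,6E)-3,7,11-trimethyldodeca-2,6,10-trien-1-yl]cyclohexane-1,2-diol | O[C@H]1CC(OC)(OC)[C@@H](O[Si](C)(C)C(C)(C)C)[C@H](O[Si](CC)(CC)CC)[C@]1(O)C/C=C(\C)CC/C=C(\C)CCC=C(C)C
F2 | step 7 | (2E,6E)-farnesyl phenyl sulfone | O=S(=O)(C/C=C(\C)CC/C=C(\C)CCC=C(C)C)c1ccccc1
F3 | step 7 | tert-butyl (4S,5R,8E,12E)-4-[(tert-butyldimethylsilyl)oxy]-6-hydroxy-3,3-dimethoxy-9,13,17-trimethyl-7-(phenylsulfonyl)-5-[(triethylsilyl)oxy]octadeca-8,12,16-trienoate | CC(C)(C)OC(=O)CC(OC)(OC)[C@@H](O[Si](C)(C)C(C)(C)C)[C@H](O[Si](CC)(CC)CC)C(O)C(/C=C(\C)CC/C=C(\C)CCC=C(C)C)S(=O)(=O)c1ccccc1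
F4 | step 7 | tert-butyl (4S,5S,8E,12E)-4-[(tert-butyldimethylsilyl)oxy]-3,3-dimethoxy-9,13,17-trimethyl-6-oxo-7-(phenylsulfonyl)-5-[(triethylsilyl)oxy]octadeca-8,12,16-trienoate | CC(C)(C)OC(=O)CC(OC)(OC)[C@@H](O[Si](C)(C)C(C)(C)C)[C@H](O[Si](CC)(CC)CC)C(=O)C(/C=C(\C)CC/C=C(\C)CCC=C(C)C)S(=O)(=O)c1ccccc1
F5 | step 7 | tert-butyl (4S,5S,8E,12E)-4-[(tert-butyldimethylsilyl)oxy]-3,3-dimethoxy-9,13,17-trimethyl-6-oxo-5-[(triethylsilyl)oxy]octadeca-8,12,16-trienoate | CC(C)(C)OC(=O)CC(OC)(OC)[C@@H](O[Si](C)(C)C(C)(C)C)[C@H](O[Si](CC)(CC)CC)C(=O)C/C=C(\C)CC/C=C(\C)CCC=C(C)C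
F6 | step 5 | (2S,3R)-2-[(tert-butyldimethylsilyl)oxy]-N-methoxy-N-methyl-3,4-bis[(triethylsilyl)oxy]butanamide | CON(C)C(=O)[C@@H](O[Si](C)(C)C(C)(C)C)[C@H](O[Si](CC)(CC)CC)CO[Si](CC)(CC)CC
F7 | step 5 | (5S,6R)-5-[(tert-butyldimethylsilyl)oxy]-6,7-bis[(triethylsilyl)oxy]hept-1-en-4-one | C=CCC(=O)[C@@H](O[Si](C)(C)C(C)(C)C)[C@H](O[Si](CC)(CC)CC)CO[Si](CC)(CC)CC
F8 | step 5 | (5S,6R)-5-[(tert-butyldimethylsilyl)oxy]-4,4-dimethoxy-6,7-bis[(triethylsilyl)oxy]hept-1-ene | C=CCC(OC)(OC)[C@@H](O[Si](C)(C)C(C)(C)C)[C@H](O[Si](CC)(CC)CC)CO[Si](CC)(CC)CC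
F9 | step 5 | methyl (4S,5R)-4-[(tert-butyldimethylsilyl)oxy]-3,3-dimethoxy-5,6-bis[(triethylsilyl)oxy]hexanoate | COC(=O)CC(OC)(OC)[C@@H](O[Si](C)(C)C(C)(C)C)[C@H](O[Si](CC)(CC)CC)CO[Si](CC)(CC)CC
F10 | step 5 | methyl (4S,5S)-4-[(tert-butyldimethylsilyl)oxy]-3,3-dimethoxy-6-oxo-5-[(triethylsilyl)oxy]hexanoate | COC(=O)CC(OC)(OC)[C@@H](O[Si](C)(C)C(C)(C)C)[C@H](O[Si](CC)(CC)CC)C=O
F11 | step 5 | methyl (4S,5R,8E,12E)-4-[(tert-butyldimethylsilyl)oxy]-6-hydroxy-3,3-dimethoxy-9,13,17-trimethyl-5-[(triethylsilyl)oxy]octadeca-8,12,16-trienoate | COC(=O)CC(OC)(OC)[C@@H](O[Si](C)(C)C(C)(C)C)[C@H](O[Si](CC)(CC)CC)C(O)C/C=C(\C)CC/C=C(\C)CCC=C(C)C
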